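**Retrosynthetic overview**
1. The dihydropyranone is closed last: its lactone C–O bond opens to a δ-silyloxy (Z)-enoate, whose C3=C4 bond is cut by a Z-selective Ando-type Horner–Wadsworth–Emmons reaction into a β-silyloxy aldehyde and an α-alkylated phosphonoacetate.
2. The butyrolactone is closed first, from a γ-hydroxy tert-butyl ester. The bond between the two stereocentres is the key disconnection: an intermolecular Evans syn-aldol of a succinate-derived N-acyl oxazolidinone with 3-(benzyloxy)propanal sets both stereocentres at once.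
3. The side chain comes from alkylating the phosphonoacetate with a homoallylic iodide. Its E-trisubstituted alkene is made by Cp2ZrCl2-catalysed methylalumination of a terminal alkyne and trapping with ethylene oxide.
4. Ring order: trimethylcyclohexene ring purchased (dihydro-β-ionone), then butyrolactone, then dihydropyranone.

Assumption: the target is read as (6R) at the pyranone carbinol carbon and (3R) at the oxolanone ring carbon; dihydro-β-ionone, mono-tert-butyl succinate, (S)-4-benzyl-2-oxazolidinone, 3-(benzyloxy)propan-1-ol, ethylene oxide and ethyl [bis(2-methylphenoxy)phosphoryl]acetate are taken as purchasable.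

**Route**

Step 1
Reactants: 1 4-tert-butoxy-4-oxobutanoic acid (mono-tert-butyl succinate); 2 (4S)-4-benzyl-1,3-oxazolidin-2-one
Product: 4 tert-butyl 4-[(4S)-4-benzyl-2-oxo-1,3-oxazolidin-3-yl]-4-oxobutanoate, via mixed pivalic anhydride 3 (not isolated)
Conditions: PivCl, Et3N, THF, −20 °C; then LiCl, 2, −20 °C → rt
Reagents that add atoms: none
Why: Evans N-acylation through the mixed pivalic anhydride (LiCl/Et3N variant) acylates the oxazolidinone at the unhindered succinyl carbonyl and leaves the tert-butyl ester untouched.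

Step 2
Reactants: 5 3-(benzyloxy)propan-1-ol
Product: 6 3-(benzyloxy)propanal
Conditions: TEMPO (10 mol %), PhI(OAc)2, CH2Cl2, rt
Reagents that add atoms: none
Why: TEMPO/PhI(OAc)2 oxidation of a primary alcohol stops at the aldehyde, and the non-basic medium avoids β-elimination of benzyl alcohol.

Step 3
Reactants: 4 tert-butyl 4-[(4S)-4-benzyl-2-oxo-1,3-oxazolidin-3-yl]-4-oxobutanoate; 6 3-(benzyloxy)propanal
Product: 9 tert-butyl (3S,4R)-3-[(4S)-4-benzyl-2-oxo-1,3-oxazolidine-3-carbonyl]-6-(benzyloxy)-4-hydroxyhexanoate, via Z-boron enolate 7 (not isolated), via boron aldolate 8 (not isolated)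
Conditions: n-Bu2BOTf, iPr2NEt, CH2Cl2, 0 °C; then 6, −78 → 0 °C; then pH 7 buffer, MeOH, 30% H2O2, 0 °C
Reagents that add atoms: none
Why: Evans syn-aldol reaction in which only the imide is enolised to the Z-boron enolate, which adds to the aldehyde through a Zimmerman–Traxler chair on the face away from the benzyl group, setting (3S,4R); these centres become (3R) of the oxolanone (the descriptor changes only because CIP priorities change on reduction) and (6R) of the pyranone.

Step 4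
Reactants: 9 tert-butyl (3S,4R)-3-[(4S)-4-benzyl-2-oxo-1,3-oxazolidine-3-carbonyl]-6-(benzyloxy)-4-hydroxyhexanoate
Product: 10 tert-butyl (3S,4R)-3-[(4S)-4-benzyl-2-oxo-1,3-oxazolidine-3-carbonyl]-6-(benzyloxy)-4-[(tert-butyldimethylsilyl)oxy]hexanoate
Conditions: TBSOTf, 2,6-lutidine, CH2Cl2, −78 → 0 °C
Reagents that add atoms: tert-butyldimethylsilyl trifluoromethanesulfonate (TBSOTf), CC(C)(C)[Si](C)(C)OS(=O)(=O)C(F)(F)F
Why: Silyl ether formation with the reactive triflate caps the hindered aldol hydroxyl before it can lactonise onto the ester or undergo retro-aldol, and at low temperature is much faster than attack on the tert-butyl ester.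

Step 5
Reactants: 10 tert-butyl (3S,4R)-3-[(4S)-4-benzyl-2-oxo-1,3-oxazolidine-3-carbonyl]-6-(benzyloxy)-4-[(tert-butyldimethylsilyl)oxy]hexanoate
Product: 11 tert-butyl (3R,4R)-6-(benzyloxy)-4-[(tert-butyldimethylsilyl)oxy]-3-(hydroxymethyl)hexanoate
Conditions: LiBH4, H2O (1.1 equiv), Et2O, 0 °C
Reagents that add atoms: none
Why: Reductive cleavage of the N-acyl oxazolidinone with LiBH4 reduces the activated imide carbonyl to the primary alcohol in preference to the hindered tert-butyl ester, releases the recoverable auxiliary and touches neither stereocentre.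

Step 6
Reactants: 11 tert-butyl (3R,4R)-6-(benzyloxy)-4-[(tert-butyldimethylsilyl)oxy]-3-(hydroxymethyl)hexanoate
Product: 12 (4R)-4-[(1R)-3-(benzyloxy)-1-[(tert-butyldimethylsilyl)oxy]propyl]oxolan-2-one
Conditions: p-TsOH·H2O (5 mol %), toluene, 50 °C
Reagents that add atoms: none
Why: Acid-catalysed lactonisation (intramolecular transesterification) of the γ-hydroxy tert-butyl ester closes the five-membered lactone, while anhydrous catalytic acid spares the secondary TBS ether and the benzyl ether.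

Step 7
Reactants: 12 (4R)-4-[(1R)-3-(benzyloxy)-1-[(tert-butyldimethylsilyl)oxy]propyl]oxolan-2-one
Product: 13 (4R)-4-[(1R)-1-[(tert-butyldimethylsilyl)oxy]-3-hydroxypropyl]oxolan-2-one
Conditions: H2 (1 atm), 10% Pd/C, EtOAc, rt
Reagents that add atoms: none
Why: Hydrogenolysis of the benzyl ether is clean here because no alkene is yet present and the silyl ether and lactone are inert in EtOAc.

Step 8
Reactants: 13 (4R)-4-[(1R)-1-[(tert-butyldimethylsilyl)oxy]-3-hydroxypropyl]oxolan-2-one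
Product: 14 (3R)-3-[(tert-butyldimethylsilyl)oxy]-3-[(3R)-5-oxooxolan-3-yl]propanal
Conditions: TEMPO (10 mol %), PhI(OAc)2, CH2Cl2, rt; used crude
Reagents that add atoms: none
Why: TEMPO/PhI(OAc)2 oxidation gives the aldehyde under non-basic conditions, so the β-silyloxy aldehyde does not eliminate and the carbinol centre is not disturbed.

Step 9
Reactants: 15 4-(2,6,6-trimethylcyclohex-1-en-1-yl)butan-2-one (dihydro-β-ionone)
Product: 17 2-(but-3-yn-1-yl)-1,3,3-trimethylcyclohex-1-ene, via enol phosphate 16 (not isolated)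
Conditions: LiN(iPr)2 (1.05 equiv), THF, −78 °C; ClP(O)(OEt)2, −78 °C → rt; then LiN(iPr)2 (2.3 equiv), −78 °C → rt; H2O quench
Reagents that add atoms: none
Why: Negishi methyl ketone to terminal alkyne conversion, in which kinetic deprotonation at the methyl group and O-phosphorylation give the terminal enol phosphate, and excess amide base eliminates phosphate and holds the product as the acetylide until quench.

Step 10
Reactants: 17 2-(but-3-yn-1-yl)-1,3,3-trimethylcyclohex-1-ene; 18 oxirane (ethylene oxide)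
Product: 21 (3E)-4-methyl-6-(2,6,6-trimethylcyclohex-1-en-1-yl)hex-3-en-1-ol, via alkenylalane 19 (not isolated), via lithium alkenylaluminate 20 (not isolated)
Conditions: Me3Al (2 equiv), Cp2ZrCl2 (25 mol %), ClCH2CH2Cl, rt; evaporate; n-BuLi, hexane/THF, −78 °C; then 18, −78 °C → rt; aq. HCl
Reagents that add atoms: trimethylaluminium (Me3Al), C[Al](C)C
Why: Negishi Cp2ZrCl2-catalysed carboalumination adds methyl and aluminium syn across the alkyne with methyl on the internal carbon, and the derived aluminate opens the epoxide with retention at the alkenyl carbon, which fixes the E-trisubstituted alkene.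

Step 11
Reactants: 21 (3E)-4-methyl-6-(2,6,6-trimethylcyclohex-1-en-1-yl)hex-3-en-1-ol
Product: 22 2-[(3E)-6-iodo-3-methylhex-3-en-1-yl]-1,3,3-trimethylcyclohex-1-ene
Conditions: I2, PPh3, imidazole, CH2Cl2, 0 °C → rt
Reagents that add atoms: iodine (I2), II
Why: Appel-type iodination is an SN2 displacement of the primary alkoxyphosphonium under near-neutral conditions that do not isomerise either alkene.

Step 12
Reactants: 22 2-[(3E)-6-iodo-3-methylhex-3-en-1-yl]-1,3,3-trimethylcyclohex-1-ene; 23 ethyl 2-[bis(2-methylphenoxy)phosphoryl]acetate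
Product: 24 ethyl (5E)-2-[bis(2-methylphenoxy)phosphoryl]-6-methyl-8-(2,6,6-trimethylcyclohex-1-en-1-yl)oct-5-enoate (racemic at C2)
Conditions: 23 (1.3 equiv), NaH, DMSO, rt; then 22, rt → 50 °C
Reagents that add atoms: none
Why: C-alkylation (SN2) of the stabilised phosphonoacetate anion with a primary iodide; the soft, weakly basic anion favours substitution over E2 and the excess of 23 suppresses dialkylation.

Step 13
Reactants: 14 (3R)-3-[(tert-butyldimethylsilyl)oxy]-3-[(3R)-5-oxooxolan-3-yl]propanal; 24 ethyl (5E)-2-[bis(2-methylphenoxy)phosphoryl]-6-methyl-8-(2,6,6-trimethylcyclohex-1-en-1-yl)oct-5-enoate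
Product: 25 ethyl (2Z,5R)-5-[(tert-butyldimethylsilyl)oxy]-2-[(3E)-4-methyl-6-(2,6,6-trimethylcyclohex-1-en-1-yl)hex-3-en-1-yl]-5-[(3R)-5-oxooxolan-3-yl]pent-2-enoate
Conditions: 24 (1.2 equiv), NaH, THF, 0 °C; then 14, −78 → 0 °C
Reagents that add atoms: none
Why: Ando-type Z-selective Horner–Wadsworth–Emmons olefination, in which the electron-poor diaryl phosphonate collapses quickly from the kinetic adduct to the (2Z)-enoate (ester cis to the aldehyde-derived chain), and the low temperature spares the lactone and the β-silyloxy aldehyde.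

Step 14
Reactants: 25 ethyl (2Z,5R)-5-[(tert-butyldimethylsilyl)oxy]-2-[(3E)-4-methyl-6-(2,6,6-trimethylcyclohex-1-en-1-yl)hex-3-en-1-yl]-5-[(3R)-5-oxooxolan-3-yl]pent-2-enoate
Product: 27 (6R)-3-[(3E)-4-methyl-6-(2,6,6-trimethylcyclohex-1-en-1-yl)hex-3-en-1-yl]-6-[(3R)-5-oxooxolan-3-yl]-5,6-dihydro-2H-pyran-2-one (target), via hydroxy ester 26 (not isolated)
Conditions: HF·pyridine, pyridine, THF, 0 °C → rt; then PPTS (10 mol %), toluene, 60 °C
Reagents that add atoms: none
Why: Desilylation followed by acid-catalysed lactonisation, in which the Z-alkene holds the freed hydroxyl next to the ester so six-ring closure with loss of ethanol is fast, whereas attack on the butyrolactone carbonyl would need a strained bicyclo[2.2.1] intermediate; the mild acid leaves the 1,5-diene untouched.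

**Compound list**
1 | 4-tert-butoxy-4-oxobutanoic acid (mono-tert-butyl succinate) | OC(=O)CCC(=O)OC(C)(C)C | starting material
2 | (4S)-4-benzyl-1,3-oxazolidin-2-one | O=C1N[C@@H](Cc2ccccc2)CO1 | starting material
3 | 4-tert-butoxy-4-oxobutanoic pivalic anhydride | CC(C)(C)C(=O)OC(=O)CCC(=O)OC(C)(C)C | intermediate
4 | tert-butyl 4-[(4S)-4-benzyl-2-oxo-1,3-oxazolidin-3-yl]-4-oxobutanoate | O=C1OC[C@H](Cc2ccccc2)N1C(=O)CCC(=O)OC(C)(C)C | intermediate
5 | 3-(benzyloxy)propan-1-ol | OCCCOCc1ccccc1 | starting material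
6 | 3-(benzyloxy)propanal | O=CCCOCc1ccccc1 | intermediate
7 | tert-butyl (3Z)-4-[(4S)-4-benzyl-2-oxo-1,3-oxazolidin-3-yl]-4-[(dibutylboranyl)oxy]but-3-enoate (Z-boron enolate) | O=C1OC[C@H](Cc2ccccc2)N1/C(OB(CCCC)CCCC)=C/CC(=O)OC(C)(C)C | intermediate
8 | tert-butyl (3S,4R)-3-[(4S)-4-benzyl-2-oxo-1,3-oxazolidine-3-carbonyl]-6-(benzyloxy)-4-[(dibutylboranyl)oxy]hexanoate (boron aldolate) | O=C1OC[C@H](Cc2ccccc2)N1C(=O)[C@@H](CC(=O)OC(C)(C)C)[C@H](OB(CCCC)CCCC)CCOCc1ccccc1 | intermediate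
9 | tert-butyl (3S,4R)-3-[(4S)-4-benzyl-2-oxo-1,3-oxazolidine-3-carbonyl]-6-(benzyloxy)-4-hydroxyhexanoate | O=C1OC[C@H](Cc2ccccc2)N1C(=O)[C@@H](CC(=O)OC(C)(C)C)[C@H](O)CCOCc1ccccc1 | intermediate
10 | tert-butyl (3S,4R)-3-[(4S)-4-benzyl-2-oxo-1,3-oxazolidine-3-carbonyl]-6-(benzyloxy)-4-[(tert-butyldimethylsilyl)oxy]hexanoate | O=C1OC[C@H](Cc2ccccc2)N1C(=O)[C@@H](CC(=O)OC(C)(C)C)[C@H](O[Si](C)(C)C(C)(C)C)CCOCc1ccccc1 | intermediate
11 | tert-butyl (3R,4R)-6-(benzyloxy)-4-[(tert-butyldimethylsilyl)oxy]-3-(hydroxymethyl)hexanoate | OC[C@@H](CC(=O)OC(C)(C)C)[C@H](O[Si](C)(C)C(C)(C)C)CCOCc1ccccc1 | intermediate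
12 | (4R)-4-[(1R)-3-(benzyloxy)-1-[(tert-butyldimethylsilyl)oxy]propyl]oxolan-2-one | O=C1C[C@H](CO1)[C@H](O[Si](C)(C)C(C)(C)C)CCOCc1ccccc1 | intermediate
13 | (4R)-4-[(1R)-1-[(tert-butyldimethylsilyl)oxy]-3-hydroxypropyl]oxolan-2-one | O=C1C[C@H](CO1)[C@H](O[Si](C)(C)C(C)(C)C)CCO | intermediate
14 | (3R)-3-[(tert-butyldimethylsilyl)oxy]-3-[(3R)-5-oxooxolan-3-yl]propanal | O=C1C[C@H](CO1)[C@H](O[Si](C)(C)C(C)(C)C)CC=O | intermediate
15 | 4-(2,6,6-trimethylcyclohex-1-en-1-yl)butan-2-one (dihydro-β-ionone) | CC(=O)CCC1=C(C)CCCC1(C)C | starting material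
16 | diethyl 4-(2,6,6-trimethylcyclohex-1-en-1-yl)but-1-en-2-yl phosphate | C=C(CCC1=C(C)CCCC1(C)C)OP(=O)(OCC)OCC | intermediate
17 | 2-(but-3-yn-1-yl)-1,3,3-trimethylcyclohex-1-ene | C#CCCC1=C(C)CCCC1(C)C | intermediate
18 | oxirane (ethylene oxide) | C1CO1 | starting material
19 | dimethyl[(1E)-2-methyl-4-(2,6,6-trimethylcyclohex-1-en-1-yl)but-1-en-1-yl]alane | C[Al](C)/C=C(\C)CCC1=C(C)CCCC1(C)C | intermediate
20 | lithium butyl(dimethyl)[(1E)-2-methyl-4-(2,6,6-trimethylcyclohex-1-en-1-yl)but-1-en-1-yl]aluminate | [Li+].CCCC[Al-](C)(C)/C=C(\C)CCC1=C(C)CCCC1(C)C | intermediate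
21 | (3E)-4-methyl-6-(2,6,6-trimethylcyclohex-1-en-1-yl)hex-3-en-1-ol | OCC/C=C(\C)CCC1=C(C)CCCC1(C)C | intermediate
22 | 2-[(3E)-6-iodo-3-methylhex-3-en-1-yl]-1,3,3-trimethylcyclohex-1-ene | ICC/C=C(\C)CCC1=C(C)CCCC1(C)C | intermediate
23 | ethyl 2-[bis(2-methylphenoxy)phosphoryl]acetate | CCOC(=O)CP(=O)(Oc1ccccc1C)Oc1ccccc1C | starting material
24 | ethyl (5E)-2-[bis(2-methylphenoxy)phosphoryl]-6-methyl-8-(2,6,6-trimethylcyclohex-1-en-1-yl)oct-5-enoate (racemic at C2) | CCOC(=O)C(CC/C=C(\C)CCC1=C(C)CCCC1(C)C)P(=O)(Oc1ccccc1C)Oc1ccccc1C | intermediate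
25 | ethyl (2Z,5R)-5-[(tert-butyldimethylsilyl)oxy]-2-[(3E)-4-methyl-6-(2,6,6-trimethylcyclohex-1-en-1-yl)hex-3-en-1-yl]-5-[(3R)-5-oxooxolan-3-yl]pent-2-enoate | CCOC(=O)/C(CC/C=C(\C)CCC1=C(C)CCCC1(C)C)=C\C[C@@H](O[Si](C)(C)C(C)(C)C)[C@H]1COC(=O)C1 | intermediate
26 | ethyl (2Z,5R)-5-hydroxy-2-[(3E)-4-methyl-6-(2,6,6-trimethylcyclohex-1-en-1-yl)hex-3-en-1-yl]-5-[(3R)-5-oxooxolan-3-yl]pent-2-enoate | CCOC(=O)/C(CC/C=C(\C)CCC1=C(C)CCCC1(C)C)=C\C[C@@H](O)[C@H]1COC(=O)C1 | intermediate
27 | (6R)-3-[(3E)-4-methyl-6-(2,6,6-trimethylcyclohex-1-en-1-yl)hex-3-en-1-yl]-6-[(3R)-5-oxooxolan-3-yl]-5,6-dihydro-2H-pyran-2-one | CC1=C(CC/C(C)=C/CCC2=CC[C@H]([C@H]3COC(=O)C3)OC2=O)C(C)(C)CCC1 | target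

**Totals**
Total step count: 14.
Longest linear sequence: 9 steps (steps 1, 3, 4, 5, 6, 7, 8, 13, 14, from 1 and 2). The side-chain branch is 6 steps (9 to 14), and step 2 is a one-step side preparation.

**Steps most likely to fail, with fallbacks**

Step 10 (methylalumination and ethylene oxide trapping). The alkenylalane is moisture-sensitive and epoxide opening by the aluminate can be low-yielding. The fallback sets out from 15 and comes back to the route at 22, bypassing steps 9 to 11. Cyclopropylmagnesium bromide (c-C3H5MgBr, THF, 0 °C) is added to the ketone to give 2-cyclopropyl-4-(2,6,6-trimethylcyclohex-1-en-1-yl)butan-2-ol F1. A Julia-type cyclopropylcarbinyl to homoallyl rearrangement with MgI2 in refluxing Et2O then opens the ring directly to iodide 22. The E isomer is expected as the major product (roughly 4:1), and the Z isomer is removed on AgNO3-impregnated silica.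

Step 12 (alkylation of the diaryl phosphonoacetate with the homoallylic iodide). Risks are E2 elimination to the 1,3-diene, dialkylation and a sluggish hindered anion. The fallback sets out from 14 and 22 and comes back at 27; the side chain is attached by sp3–sp2 cross-coupling instead of enolate alkylation.
- Aldehyde 14 is olefinated with unalkylated 23 (NaH, THF, −78 °C; highly Z-selective for the disubstituted case) to ethyl (2Z,5R)-5-[(tert-butyldimethylsilyl)oxy]-5-[(3R)-5-oxooxolan-3-yl]pent-2-enoate F2.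
- HF·pyridine gives ethyl (2Z,5R)-5-hydroxy-5-[(3R)-5-oxooxolan-3-yl]pent-2-enoate F3, which closes under PPTS to (6R)-6-[(3R)-5-oxooxolan-3-yl]-5,6-dihydro-2H-pyran-2-one F4.
- α-Iodination with I2/pyridine in CH2Cl2 gives (6R)-3-iodo-6-[(3R)-5-oxooxolan-3-yl]-5,6-dihydro-2H-pyran-2-one F5.
- Iodide 22 is converted with Zn dust and LiCl in THF into iodo[(3E)-4-methyl-6-(2,6,6-trimethylcyclohex-1-en-1-yl)hex-3-en-1-yl]zinc F6.
- Negishi coupling of F5 with F6 using PdCl2(dppf) (5 mol %) in THF at rt gives 27.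

Step 13 (Z-selective olefination with the α-branched phosphonate). Risks are incomplete Z selectivity, slow addition of the hindered anion and base-induced β-elimination of the silyloxy aldehyde. The fallback sets out from 14 and 22 and comes back at 27; the ring alkene is made by ring-closing metathesis, so its geometry is fixed by the ring.
- Wittig methylenation of 14 (Ph3PCH3Br, KN(SiMe3)2, THF, −78 → 0 °C) gives (4R)-4-[(1R)-1-[(tert-butyldimethylsilyl)oxy]but-3-en-1-yl]oxolan-2-one F7, and HF·pyridine gives (4R)-4-[(1R)-1-hydroxybut-3-en-1-yl]oxolan-2-one F8.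
- Iodide 22 alkylates diethyl malonate (NaH, THF/DMF) to diethyl 2-[(3E)-4-methyl-6-(2,6,6-trimethylcyclohex-1-en-1-yl)hex-3-en-1-yl]propanedioate F9.
- Saponification (KOH, EtOH/H2O) gives 2-[(3E)-4-methyl-6-(2,6,6-trimethylcyclohex-1-en-1-yl)hex-3-en-1-yl]propanedioic acid F10.
- Decarboxylative Mannich methylenation (paraformaldehyde, Et2NH, EtOAc, reflux) gives (5E)-6-methyl-2-methylidene-8-(2,6,6-trimethylcyclohex-1-en-1-yl)oct-5-enoic acid F11.
- Esterification of F8 with F11 (DCC, DMAP, CH2Cl2, 0 °C) gives (1R)-1-[(3R)-5-oxooxolan-3-yl]but-3-en-1-yl (5E)-6-methyl-2-methylidene-8-(2,6,6-trimethylcyclohex-1-en-1-yl)oct-5-enoate F12.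
- Ring-closing metathesis with second-generation Grubbs catalyst (H2IMes)(PCy3)Cl2Ru=CHPh (5–10 mol %, CH2Cl2, 40 °C) closes the dihydropyranone to 27. The chain trisubstituted alkene could only form a cyclobutene or a nine-membered ring, so it does not compete.

**Further compounds**
F1 | step 10 | 2-cyclopropyl-4-(2,6,6-trimethylcyclohex-1-en-1-yl)butan-2-ol (racemic) | CC(O)(CCC1=C(C)CCCC1(C)C)C1CC1
F2 | step 12 | ethyl (2Z,5R)-5-[(tert-butyldimethylsilyl)oxy]-5-[(3R)-5-oxooxolan-3-yl]pent-2-enoate | CCOC(=O)/C=C\C[C@@H](O[Si](C)(C)C(C)(C)C)[C@H]1COC(=O)C1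
F3 | step 12 | ethyl (2Z,5R)-5-hydroxy-5-[(3R)-5-oxooxolan-3-yl]pent-2-enoate | CCOC(=O)/C=C\C[C@@H](O)[C@H]1COC(=O)C1
F4 | step 12 | (6R)-6-[(3R)-5-oxooxolan-3-yl]-5,6-dihydro-2H-pyran-2-one | O=C1C=CC[C@H]([C@H]2COC(=O)C2)O1
F5 | step 12 | (6R)-3-iodo-6-[(3R)-5-oxooxolan-3-yl]-5,6-dihydro-2H-pyran-2-one | O=C1C(I)=CC[C@H]([C@H]2COC(=O)C2)O1
F6 | step 12 | iodo[(3E)-4-methyl-6-(2,6,6-trimethylcyclohex-1-en-1-yl)hex-3-en-1-yl]zinc | I[Zn]CC/C=C(\C)CCC1=C(C)CCCC1(C)C
F7 | step 13 | (4R)-4-[(1R)-1-[(tert-butyldimethylsilyl)oxy]but-3-en-1-yl]oxolan-2-one | O=C1C[C@H](CO1)[C@H](O[Si](C)(C)C(C)(C)C)CC=C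
F8 | step 13 | (4R)-4-[(1R)-1-hydroxybut-3-en-1-yl]oxolan-2-one | O=C1C[C@H](CO1)[C@H](O)CC=C
F9 | step 13 | diethyl 2-[(3E)-4-methyl-6-(2,6,6-trimethylcyclohex-1-en-1-yl)hex-3-en-1-yl]propanedioate | CCOC(=O)C(CC/C=C(\C)CCC1=C(C)CCCC1(C)C)C(=O)OCC
F10 | step 13 | 2-[(3E)-4-methyl-6-(2,6,6-trimethylcyclohex-1-en-1-yl)hex-3-en-1-yl]propanedioic acid | OC(=O)C(CC/C=C(\C)CCC1=C(C)CCCC1(C)C)C(=O)O
F11 | step 13 | (5E)-6-methyl-2-methylidene-8-(2,6,6-trimethylcyclohex-1-en-1-yl)oct-5-enoic acid | C=C(CC/C=C(\C)CCC1=C(C)CCCC1(C)C)C(=O)O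
F12 | step 13 | (1R)-1-[(3R)-5-oxooxolan-3-yl]but-3-en-1-yl (5E)-6-methyl-2-methylidene-8-(2,6,6-trimethylcyclohex-1-en-1-yl)oct-5-enoate | C=CC[C@H]([C@H]1COC(=O)C1)OC(=O)C(=C)CC/C=C(\C)CCC1=C(C)CCCC1(C)C
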